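**Retrosynthetic overview**
1. Target 11 is opened at the O1–C2 bond of ring C to give the open chalcone 9. An enantioselective 6-endo oxa-Michael closure forms ring C and sets C2 in the last step, so the labile C2 centre never sees base or hot Lewis acid.
2. Chalcone 9 comes from acetophenone 6 and benzaldehyde 7 by Claisen–Schmidt condensation (Cα=Cβ).
3. Acetophenone 6 comes from phloroacetophenone 3 and two equivalents of 2,3-dihydroxybenzyl alcohol 2 by double ortho-quinone-methide C-benzylation at C3' and C5'.
4. Alcohol 2 comes from 2,3-dihydroxybenzaldehyde 1 by reduction. Ring A, ring B and both catechol rings are bought as arenes; ring C is the only ring formed.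

The enantiomer of the acid catalyst of step 4 that gives the (2S)-flavanone is chosen by trial; the sense of induction is checked on the first run (chiral HPLC and circular dichroism).

**Step 1**
Reactants: 1 2,3-dihydroxybenzaldehyde
Product: 2 2,3-dihydroxybenzyl alcohol
Conditions: NaBH4 (1.2 equiv), MeOH, 0 °C to rt, 1 h, Ar; aq. NH4Cl (pH 5–6, 0 °C), EtOAc extraction
Reagents that add atoms: none
Why: Borohydride reduction of the aryl aldehyde gives the benzylic alcohol, the catechol being held as a borate and released on the mildly acidic work-up (kept cold to avoid ortho-quinone-methide oligomerisation); no stereocentre is formed.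

**Step 2**
Reactants: 2 2,3-dihydroxybenzyl alcohol; 3 1-(2,4,6-trihydroxyphenyl)ethanone (2',4',6'-trihydroxyacetophenone)
Product: 6 1-[3,5-bis(2,3-dihydroxybenzyl)-2,4,6-trihydroxyphenyl]ethanone, via ortho-quinone methide 4 (not isolated), via monobenzylated acetophenone 5 (not isolated)
Conditions: ZnCl2 (anhydrous, 3 equiv), 1,4-dioxane, 90 °C, Ar; 2 (2.3 equiv) added over 4 h
Reagents that add atoms: none
Why: ZnCl2 ionises the ortho-hydroxybenzyl alcohol to ortho-quinone methide 4, which is trapped by the most electron-rich arene present in a Friedel–Crafts-type conjugate C-alkylation, first at C3' (giving 5) and then at C5', the only two free positions of the acylphloroglucinol ring, the same manifold that installs 2-hydroxybenzyl groups on acylphloroglucinol-type A rings; slow addition of 2 limits its self-condensation and no stereocentre is formed.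

**Step 3**
Reactants: 6 1-[3,5-bis(2,3-dihydroxybenzyl)-2,4,6-trihydroxyphenyl]ethanone; 7 benzaldehyde
Product: 9 (E)-1-[3,5-bis(2,3-dihydroxybenzyl)-2,4,6-trihydroxyphenyl]-3-phenylprop-2-en-1-one, via aldol adduct 8 (not isolated)
Conditions: LiN(SiMe3)2 (8.5 equiv), THF, –78 °C; 7 (1.3 equiv), –78 °C to rt, 16 h, Ar, dark; poured into ice-cold 1 M HCl (pH 3), fast EtOAc extraction, evaporation below 25 °C, Sephadex LH-20
Reagents that add atoms: none
Why: One equivalent of lithium amide per acidic proton gives the heptaphenoxide enolate, which adds to benzaldehyde to give 8 and loses hydroxide by E1cB to the (E)-chalcone (Claisen–Schmidt condensation, precedented for unprotected polyhydroxyacetophenones); in strong base the open chalcone phenoxide is the stable form, the cold acid quench keeps ring C open, any racemic flavanone is removed before step 4, and no stereocentre remains.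

**Step 4**
Reactants: 9 (E)-1-[3,5-bis(2,3-dihydroxybenzyl)-2,4,6-trihydroxyphenyl]-3-phenylprop-2-en-1-one
Product: 11 (2S)-6,8-bis(2,3-dihydroxybenzyl)-5,7-dihydroxy-2-phenylchroman-4-one, via flavanone enol 10 (not isolated)
Conditions: the appropriate enantiomer of 1,1,1-trifluoro-N-[4-oxido-2,6-bis(2,4,6-triisopropylphenyl)dinaphtho[2,1-d:1',2'-f][1,3,2]dioxaphosphepin-4-yl]methanesulfonamide (C51H57F3NO5PS, 5 mol%), cyclopentyl methyl ether/EtOAc 4:1, 0 °C, 24–48 h, Ar, dark; filtration through a short silica pad, recrystallisation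
Reagents that add atoms: none
Why: Proposed new method: enantioselective Brønsted-acid-catalysed 6-endo-trig oxa-Michael closure of an unactivated, fully unprotected 2',6'-dihydroxychalcone, in which the 6'-OH···O=C hydrogen bond holds the aryl ketone planar, the acidic N–H of the phosphoramide hydrogen-bonds/protonates the carbonyl oxygen (making C-β electrophilic) while its P=O accepts the proton of the attacking 2'-OH, so that the C2–O1 bond forms in a two-point-bound complex whose triisopropylphenyl walls leave only the Si face of C-β open and give the (2S)-enol 10, which tautomerises to the ketone; the two ortho hydroxyls are equivalent so either gives the same product, the other phenols cannot reach C-β (rings of ten or more atoms), and acid rather than base avoids retro-oxa-Michael racemisation and catechol autoxidation; closest known reaction type: chiral phosphoric acid-catalysed intramolecular aza-Michael cyclisation of 2'-aminochalcones to 2-aryl-2,3-dihydroquinolin-4-ones, and amine–thiourea-catalysed oxa-Michael closure of ester-activated 2'-hydroxychalcones.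

**Compound list**
1 | 2,3-dihydroxybenzaldehyde | O=Cc1cccc(O)c1O | starting material
2 | 2,3-dihydroxybenzyl alcohol | OCc1cccc(O)c1O | intermediate
3 | 1-(2,4,6-trihydroxyphenyl)ethanone (2',4',6'-trihydroxyacetophenone) | CC(=O)c1c(O)cc(O)cc1O | starting material
4 | 2-hydroxy-6-methylidenecyclohexa-2,4-dien-1-one (ortho-quinone methide) | C=C1C=CC=C(O)C1=O | intermediate
5 | 1-[3-(2,3-dihydroxybenzyl)-2,4,6-trihydroxyphenyl]ethanone | CC(=O)c1c(O)cc(O)c(Cc2cccc(O)c2O)c1O | intermediate
6 | 1-[3,5-bis(2,3-dihydroxybenzyl)-2,4,6-trihydroxyphenyl]ethanone | CC(=O)c1c(O)c(Cc2cccc(O)c2O)c(O)c(Cc2cccc(O)c2O)c1O | intermediate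
7 | benzaldehyde | O=Cc1ccccc1 | starting material
8 | racemic 1-[3,5-bis(2,3-dihydroxybenzyl)-2,4,6-trihydroxyphenyl]-3-hydroxy-3-phenylpropan-1-one (aldol adduct) | O=C(CC(O)c1ccccc1)c1c(O)c(Cc2cccc(O)c2O)c(O)c(Cc2cccc(O)c2O)c1O | intermediate
9 | (E)-1-[3,5-bis(2,3-dihydroxybenzyl)-2,4,6-trihydroxyphenyl]-3-phenylprop-2-en-1-one | O=C(/C=C/c1ccccc1)c1c(O)c(Cc2cccc(O)c2O)c(O)c(Cc2cccc(O)c2O)c1O | intermediate
10 | (2S)-6,8-bis(2,3-dihydroxybenzyl)-2-phenyl-2H-chromene-4,5,7-triol (flavanone enol) | OC1=C[C@@H](c2ccccc2)Oc2c(Cc3cccc(O)c3O)c(O)c(Cc3cccc(O)c3O)c(O)c21 | intermediate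
11 | (2S)-6,8-bis(2,3-dihydroxybenzyl)-5,7-dihydroxy-2-phenylchroman-4-one | O=C1C[C@@H](c2ccccc2)Oc2c(Cc3cccc(O)c3O)c(O)c(Cc3cccc(O)c3O)c(O)c21 | target

**Step count and risk**
Total steps: 4. Longest linear sequence: 4 (1 → 2 → 6 → 9 → 11).

Steps most likely to fail:

- **Step 4 (proposed new enantioselective closure).** Risks are low enantioselectivity, non-productive binding of the catalyst by the seven phenols, and racemic background closure. Fallback with known chemistry, setting out from 9 and coming back at 11: ring C is closed without stereocontrol by the classical chalcone–flavanone isomerisation (NaOAc, EtOH, reflux, Ar) to racemic 6,8-bis(2,3-dihydroxybenzyl)-5,7-dihydroxy-2-phenylchroman-4-one F6 (the same racemate as F5). The enantiomers are then separated by preparative supercritical-fluid chromatography on an amylose tris(3,5-dimethylphenylcarbamate) phase, which gives 11 directly. The unwanted (2R)-6,8-bis(2,3-dihydroxybenzyl)-5,7-dihydroxy-2-phenylchroman-4-one F7 is recycled to 9 by KOH ring opening and cold acidification.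

- **Step 3 (aldol condensation on a heptaphenol).** Risks are an insoluble polylithium salt, incomplete enolisation, and ring closure during work-up. Fallback setting out from 3 and 7 and coming back at 9: the condensation is run on the triphenol itself (LiN(SiMe3)2, 4.5 equiv, THF, –78 °C to rt), giving (E)-2',4',6'-trihydroxychalcone F3. This is cyclised (NaOAc, EtOH, reflux) to racemic 5,7-dihydroxy-2-phenylchroman-4-one F4, which can also be bought. F4 is bis-C-benzylated with 2 (ZnCl2, dioxane, 90 °C) to racemic 6,8-bis(2,3-dihydroxybenzyl)-5,7-dihydroxy-2-phenylchroman-4-one F5. F5 is opened by retro-oxa-Michael (E1cB) in concentrated aqueous KOH/EtOH under Ar, and the chalcone phenoxide solution is run into ice-cold dilute HCl to give 9. The enone is thus made by ring opening, not by an aldol on the heptaphenol.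

- **Step 2 (double C-benzylation with a free catechol).** Risks are self-condensation of 2, over-benzylation of the catechol rings, and chelation of ZnCl2 by the catechol. Fallback setting out from 3 and coming back at 6: the catechol is masked as a guaiacol. Commercial 2-hydroxy-3-methoxybenzyl alcohol F1 is coupled with 3 in the same ZnCl2/dioxane manifold to give 1-[2,4,6-trihydroxy-3,5-bis(2-hydroxy-3-methoxybenzyl)phenyl]ethanone F2. Its two methyl ethers are then cleaved with BBr3 (CH2Cl2, –78 to 0 °C, aqueous work-up) to give 6.

**Further compounds**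
F1 | step 2 | 2-hydroxy-3-methoxybenzyl alcohol | COc1cccc(CO)c1O
F2 | step 2 | 1-[2,4,6-trihydroxy-3,5-bis(2-hydroxy-3-methoxybenzyl)phenyl]ethanone | CC(=O)c1c(O)c(Cc2cccc(OC)c2O)c(O)c(Cc2cccc(OC)c2O)c1O
F3 | step 3 | (E)-2',4',6'-trihydroxychalcone | O=C(/C=C/c1ccccc1)c1c(O)cc(O)cc1O
F4 | step 3 | racemic 5,7-dihydroxy-2-phenylchroman-4-one | O=C1CC(c2ccccc2)Oc2cc(O)cc(O)c21
F5 | step 3 | racemic 6,8-bis(2,3-dihydroxybenzyl)-5,7-dihydroxy-2-phenylchroman-4-one | O=C1CC(c2ccccc2)Oc2c(Cc3cccc(O)c3O)c(O)c(Cc3cccc(O)c3O)c(O)c21
F6 | step 4 | racemic 6,8-bis(2,3-dihydroxybenzyl)-5,7-dihydroxy-2-phenylchroman-4-one | O=C1CC(c2ccccc2)Oc2c(Cc3cccc(O)c3O)c(O)c(Cc3cccc(O)c3O)c(O)c21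
F7 | step 4 | (2R)-6,8-bis(2,3-dihydroxybenzyl)-5,7-dihydroxy-2-phenylchroman-4-one | O=C1C[C@H](c2ccccc2)Oc2c(Cc3cccc(O)c3O)c(O)c(Cc3cccc(O)c3O)c(O)c21
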